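A percent of catalyst held for a minute is the unit in which these runs keep time, so two chemists planning the new flask reckon by the catalyst clock, loading as a fraction times elapsed time, which stands at 0.0500 min for that flask at 2.0 min. On it, Friday's run at 1.00 min (0.0380 min) and Sunday's at 2.50 min (0.0425 min) both read 39% target.

common to all: starting material 0.50 mM

| charge | catalyst | remark | time |
|---|---|---|---|
| Sunday's | 1.7 mol% | run made earlier |  |
| Friday's | 3.8 mol% | run made earlier |  |
| flask | 2.5 mol% |  | 2.0 min |

| run | time / min | isomer of the product A / % | target / % |
|---|---|---|---|
| Sunday's | 0.200 | 20 | 8 |
| Sunday's | 0.667 | 28 | 22 |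
| Sunday's | 1.00 | 32 | 25 |
| Sunday's | 1.50 | 30 | 33 |
| Sunday's | 2.50 | 30 | 39 |
| Friday's | 0.500 | 29 | 26 |
| Friday's | 1.00 | 32 | 39 |
| Friday's | 1.33 | 28 | 46 |
| Friday's | 2.00 | 25 | 56 |
| Friday's | 2.50 | 22 | 63 |

(each reading ± 2 percentage points)

* share of isomer of the product A in isomer of the product A plus target at 0.25 s
* share of isomer of the product A in isomer of the product A plus target at 2.0 min
* which of isomer of the product A and target there is more of at 2.0 min

- a reading or a percentage of target counts all its forms, free or not

The first chemist holds that isomer of the product A passes on to target from the first moment, so its share of the two falls along the clock from the start. Sunday's first readings give 71.4% at 0.00340 min and 56.0% at 0.0113 min, and that line runs back to 78.0% at zero clock.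

The second chemist holds that both products start side by side, so the share begins level, as a selectivity factor put in percent. Each of these readings carries 2 percentage points of scatter, so she pools those two and gets 61.5%, and I commit to her number for 0.25 s, a clock of 1.04 × 10⁻⁴ min.

The first view keeps the late end, where the share read in Friday's run sinks from 52.7% at 0.0190 min to 25.9% at 0.0950 min. There both agree: the new flask at 2.0 min matches Friday at 1.33 min (0.0505 min), giving 37.8%, with target ahead at 46% against 28%.

The forecast stands with the first chemist's high start, 83% early (73% to 97%), of which it says “This is an extrapolation and is uncertain”, then 38.5% (35% to 42%) and target ahead.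

The flask gives 64.5% at 0.25 s and 37.6% at 2.0 min, with target ahead at 44.8% against 27.1%.

    starting material + catalyst ⇌ target + catalyst, rate k1*[starting material]*[catalyst] forward; the back reaction follows from the equilibrium constant (K = 6.39, k = 1290 /M/s)
    starting material + catalyst ⇌ isomer of the product A + catalyst, rate k2*[starting material]*[catalyst] forward; the back reaction follows from the equilibrium constant (K = 1.77, k = 2350 /M/s)
    starting material + catalyst ⇌ isomer of the product B + catalyst, rate k3*[starting material]*[catalyst] forward; the back reaction follows from the equilibrium constant (K = 1.00, k = 1770 /M/s)
    starting material + target ⇌ idle adduct, settled at all times (K = 2000 /M)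
    crystals ⇌ target, rate k5*(cs5 - [target]) while solid is left; crystals form when [target] > cs5 (solubility = 0.0140 mM, k = 4.40 /s)

At 0.200 min, a clock of 0.00500 min, the flask holds 21.7% isomer of the product A against 13.2% target, a share of 62.2%. The neighbour flask with 1 mol% catalyst reaches a clock of 0.0200 min at 2.0 min, beside Friday's 0.0190 min at 0.500 min, whose readings give a share of isomer of the product A of 52.7%, and the share in that neighbour flask stands at 53.1%.

The readings were computed for an exercise, and the scatter is random.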